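Benzofuran numbering is used (O1, C2, C3, C3a, C4–C7, C7a). The carbocyclic ring B is a 4,4-disubstituted cyclohexadienone whose C3a–H parent is a phenol, and its vinylogous ester O1–C7a=C7–C6=O marks C7a as a carboxyl-level carbon with C3a as its α-carbon. Ring B is therefore grown in one operation onto a cis γ-aryl-β-methyl thionolactone (C7a, C3a) with the dienolate of a methoxy enaminone (C7, C6, C5, C4), forming C7–C7a and C3a–C4 with aromatization. One catalytic crotylboration sets C2 and C3; their cis aryl/methyl pair then steers a dearomatizing para-allylation that creates quaternary C3a.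

Key step: step 6

Remark (assumption): the (R) phosphoric acid is taken to deliver the (1R) carbinol in step 1, the usual sense for aryl aldehydes; if the sense were reversed, the (S) acid would be used.

Step 1
Reactants: 1 3,4,5-trimethoxybenzaldehyde
Product: 3 (1R,2S)-2-methyl-1-(3,4,5-trimethoxyphenyl)but-3-en-1-ol, via pinacol borate ester 2 (not isolated)
Conditions: (Z)-crotyl-B(pin) (1.2 equiv), (R)-TRIP phosphoric acid (5 mol %), toluene, −30 °C; aq. NaHCO3
Reagents that add atoms: (Z)-crotylboronic acid pinacol ester, C/C=C\CB1OC(C)(C)C(C)(C)O1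
Why: Chiral-phosphoric-acid-catalyzed crotylboration through a closed chair transition state, in which the Z boronate gives the syn (1R,2S) pair and the acid selects the aldehyde face.

Step 2
Reactants: 3 (1R,2S)-2-methyl-1-(3,4,5-trimethoxyphenyl)but-3-en-1-ol
Product: 5 (1R,2S)-2-methyl-1-(3,4,5-trimethoxyphenyl)butane-1,4-diol, via bis(9-BBN) adduct 4 (not isolated)
Conditions: 9-BBN (2.2 equiv), THF, 0 °C to rt; then NaOH, H2O2, 0 °C
Reagents that add atoms: hydrogen peroxide, OO
Why: Anti-Markovnikov hydroboration of the terminal alkene (the free hydroxyl consumes one equivalent of borane as the borinate) and oxidative C–B cleavage, with no stereocenter affected.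

Step 3
Reactants: 5 (1R,2S)-2-methyl-1-(3,4,5-trimethoxyphenyl)butane-1,4-diol
Product: 7 (4S,5R)-4-methyl-5-(3,4,5-trimethoxyphenyl)oxolan-2-one, via lactol 6 (not isolated)
Conditions: TEMPO (20 mol %), PhI(OAc)2 (2.5 equiv), CH2Cl2, rt
Reagents that add atoms: none
Why: Oxidative lactonization, in which the nitroxyl oxidizes the primary alcohol selectively, the benzylic hydroxyl traps the aldehyde as lactol 6 and a second oxidation gives the lactone with the cis relationship kept.

Step 4
Reactants: 7 (4S,5R)-4-methyl-5-(3,4,5-trimethoxyphenyl)oxolan-2-one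
Product: 8 (4S,5R)-4-methyl-5-(3,4,5-trimethoxyphenyl)oxolane-2-thione
Conditions: 2,4-bis(4-methoxyphenyl)-1,3,2,4-dithiadiphosphetane 2,4-disulfide (Lawesson's reagent, 0.6 equiv), toluene, 110 °C
Reagents that add atoms: Lawesson's reagent, COc1ccc(cc1)P1(=S)SP(=S)(S1)c1ccc(OC)cc1
Why: Thionation by O/S exchange through a four-membered thiaoxaphosphetane (Wittig-like), which does not involve the stereocenters.

Step 5
Reactants: 9 1-methoxypropan-2-one
Product: 10 (3Z)-4-(dimethylamino)-3-methoxybut-3-en-2-one
Conditions: Me2NCH(OMe)2 (1.2 equiv), neat, 100 °C, MeOH distilled off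
Reagents that add atoms: N,N-dimethylformamide dimethyl acetal, COC(OC)N(C)C
Why: Aminomethylenation of a ketone with an amide acetal, expected at the more acidic methoxy-bearing methylene and giving the Z enaminone with NMe2 anti to the acetyl group.

Step 6
Reactants: 8 (4S,5R)-4-methyl-5-(3,4,5-trimethoxyphenyl)oxolane-2-thione; 10 (3Z)-4-(dimethylamino)-3-methoxybut-3-en-2-one
Product: 14 (2R,3S)-5-methoxy-3-methyl-2-(3,4,5-trimethoxyphenyl)-2,3-dihydro-1-benzofuran-6-ol, via lithium dienolate 11 (not isolated), via S-methyl monothioketal 12 (not isolated), via vinylogous ester 13 (not isolated)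
Conditions: 10 (1.1 equiv), LiN(SiMe3)2 (1.1 equiv), THF, −78 °C; then 8; MeI (1.0 equiv), −78 to 0 °C; LiN(SiMe3)2 (2.2 equiv), 0 to 60 °C; aq. NH4Cl
Reagents that add atoms: none
Why: Proposed new method: the cross-conjugated dienolate 11 should add through C7 to the soft, strongly electrophilic C=S carbon C7a of 8 (thio-Claisen-type acylation), S-methylation fixes the tetrahedral thiolate as 12, and E1cB loss of methanethiolate gives the exocyclic vinylogous ester 13 with O1 retained. Further base removes a γ-proton at C3a to give a 2-oxido-hexatriene (C3a=C7a–C7=C6–C5=C4) that closes the carbocycle by thermal disrotatory 6π electrocyclization, formally a 6-endo attack of C3a on the enaminone carbon C4, and loss of dimethylamide followed by enolization aromatizes ring B to the phenolate of 14. The closest known reactions are the thio-Claisen condensation of ketone enolates with thiono esters, the sulfide-contraction route from thiocarbonyl compounds to vinylogous esters, and the cyclization–aromatization of polyketide-type dienolates. No stereocenter is formed, since C7a is sp3 only transiently and C2 and C3 are spectators that never become acidic or cationic. The step needs C–C bond formation at C=S to outrun proton transfer from the α-methylene of 8 (low temperature, lithium counter-ion), enolization of 10 only at C7 (its sole enolizable position), and C- rather than O-cyclization, which is secured because the only oxygen on C7a is the ring ether O1; if O1 were expelled instead of methanethiolate, the freed alkoxide would re-close by 5-exo addition–elimination.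

Step 7
Reactants: 14 (2R,3S)-5-methoxy-3-methyl-2-(3,4,5-trimethoxyphenyl)-2,3-dihydro-1-benzofuran-6-ol
Product: 15 (2R,3S,3aS)-5-methoxy-3-methyl-3a-(prop-2-en-1-yl)-2-(3,4,5-trimethoxyphenyl)-3,3a-dihydro-1-benzofuran-6(2H)-one
Conditions: PhI(OAc)2 (1.1 equiv), allyltrimethylsilane (5 equiv), (CF3)2CHOH/CH2Cl2, −20 °C
Reagents that add atoms: allyltrimethylsilane, C=CC[Si](C)(C)C
Why: Oxidative dearomatization of a para-alkyl phenol with carbon-nucleophile capture, in which ligand exchange at PhI(OAc)2 and loss of PhI give a phenoxonium ion that the allylsilane attacks at the para carbon C3a (Sakurai-type) from the face opposite the cis C2-aryl/C3-methyl pair, setting C3a as S.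

Compound list
1 | 3,4,5-trimethoxybenzaldehyde | COc1cc(C=O)cc(OC)c1OC | starting material
2 | 2-{[(1R,2S)-2-methyl-1-(3,4,5-trimethoxyphenyl)but-3-en-1-yl]oxy}-4,4,5,5-tetramethyl-1,3,2-dioxaborolane | CC1(C)OB(O[C@@H](c2cc(OC)c(OC)c(OC)c2)[C@H](C=C)C)OC1(C)C | intermediate
3 | (1R,2S)-2-methyl-1-(3,4,5-trimethoxyphenyl)but-3-en-1-ol | O[C@@H](c1cc(OC)c(OC)c(OC)c1)[C@H](C=C)C | intermediate
4 | 9-{[(1R,2S)-4-(9-borabicyclo[3.3.1]nonan-9-yl)-2-methyl-1-(3,4,5-trimethoxyphenyl)butyl]oxy}-9-borabicyclo[3.3.1]nonane | O([C@@H](c1cc(OC)c(OC)c(OC)c1)[C@H](CCB1C2CCCC1CCC2)C)B1C2CCCC1CCC2 | intermediate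
5 | (1R,2S)-2-methyl-1-(3,4,5-trimethoxyphenyl)butane-1,4-diol | O[C@@H](c1cc(OC)c(OC)c(OC)c1)[C@H](CCO)C | intermediate
6 | (4S,5R)-4-methyl-5-(3,4,5-trimethoxyphenyl)oxolan-2-ol (both anomers) | O1[C@@H](c2cc(OC)c(OC)c(OC)c2)[C@H](CC1O)C | intermediate
7 | (4S,5R)-4-methyl-5-(3,4,5-trimethoxyphenyl)oxolan-2-one (cis lactone) | O1[C@@H](c2cc(OC)c(OC)c(OC)c2)[C@H](CC1=O)C | intermediate
8 | (4S,5R)-4-methyl-5-(3,4,5-trimethoxyphenyl)oxolane-2-thione | O1[C@@H](c2cc(OC)c(OC)c(OC)c2)[C@H](CC1=S)C | intermediate
9 | 1-methoxypropan-2-one | COCC(C)=O | starting material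
10 | (3Z)-4-(dimethylamino)-3-methoxybut-3-en-2-one | CN(C)/C=C(\OC)C(C)=O | intermediate
11 | lithium (3Z)-4-(dimethylamino)-3-methoxybuta-1,3-dien-2-olate | CN(C)/C=C(\OC)C(=C)O[Li] | intermediate
12 | (3Z)-4-(dimethylamino)-3-methoxy-1-[(4S,5R)-4-methyl-2-(methylsulfanyl)-5-(3,4,5-trimethoxyphenyl)oxolan-2-yl]but-3-en-2-one (both epimers at oxolane C2) | O1[C@@H](c2cc(OC)c(OC)c(OC)c2)[C@H](CC1(SC)CC(=O)/C(OC)=C/N(C)C)C | intermediate
13 | (3Z)-4-(dimethylamino)-3-methoxy-1-[(4S,5R)-4-methyl-5-(3,4,5-trimethoxyphenyl)oxolan-2-ylidene]but-3-en-2-one (exocyclic alkene geometry open) | O1[C@@H](c2cc(OC)c(OC)c(OC)c2)[C@H](CC1=CC(=O)/C(OC)=C/N(C)C)C | intermediate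
14 | (2R,3S)-5-methoxy-3-methyl-2-(3,4,5-trimethoxyphenyl)-2,3-dihydro-1-benzofuran-6-ol | COc1cc2c(cc1O)O[C@@H](c1cc(OC)c(OC)c(OC)c1)[C@H]2C | intermediate
15 | (2R,3S,3aS)-5-methoxy-3-methyl-3a-(prop-2-en-1-yl)-2-(3,4,5-trimethoxyphenyl)-3,3a-dihydro-1-benzofuran-6(2H)-one | C=CC[C@]12C=C(OC)C(=O)C=C1O[C@@H](c1cc(OC)c(OC)c(OC)c1)[C@H]2C | target

Total step count: 7. Longest linear sequence: 6 (steps 1, 2, 3, 4, 6, 7).

Steps most likely to fail

Step 6 (proposed new method). Proton transfer from the α-methylene of the thionolactone to the dienolate may outrun C–C bond formation, or the S-methylated adduct may not eliminate and electrocyclize cleanly. The fallback makes the C7–C7a bond under neutral conditions by the carbenoid variant of the Eschenmoser sulfide contraction, a known coupling of diazo ketones with thiocarbonyl compounds. It sets out from 10 and 8. Dienolate 11 is trifluoroacetylated with CF3CO2CH2CF3 to (5Z)-6-(dimethylamino)-1,1,1-trifluoro-5-methoxyhex-5-ene-2,4-dione F1. Detrifluoroacetylative diazo transfer (MsN3, Et3N, MeCN) then gives (3Z)-1-diazo-4-(dimethylamino)-3-methoxybut-3-en-2-one F2. F2 and 8 with Rh2(OAc)4 (2 mol %) and PPh3 in toluene at 80 °C should couple through a thiocarbonyl ylide and a thiirane, which is desulfurized to the vinylogous ester 13. DBU is then added to the same flask and heating to 110 °C closes and aromatizes ring B, so both bonds are still formed in one operation. The route is rejoined at 14.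

Step 7. The silane may attack the methoxy-bearing carbon C5 instead of C3a, or the phenoxonium ion may lose the C3 proton (quinone methide, then benzofuran). The fallback brings the allyl group in by a sigmatropic relay and sets out from 14. IBX in DMF oxidizes the guaiacol unit, with loss of methanol, to the ortho-quinone (2R,3S)-3-methyl-2-(3,4,5-trimethoxyphenyl)-2,3-dihydro-1-benzofuran-5,6-dione F3. Allyl bromide and indium powder in THF/H2O add to the C5 carbonyl (the C6 carbonyl is a deactivated vinylogous ester) to give the ortho-quinol (2R,3S)-5-hydroxy-3-methyl-5-(prop-2-en-1-yl)-2-(3,4,5-trimethoxyphenyl)-2,3-dihydro-1-benzofuran-6(5H)-one F4. KH and 18-crown-6 in THF at 0 °C trigger the anionic oxy-Cope shift of the allyl group from C5 to C3a, and MeI caps the resulting C5 enolate on oxygen, which returns to the route at 15. Because the shift is suprafacial, the C3a configuration follows the face of the indium addition at C5, so a chromatographic separation of C3a epimers has to be allowed for.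

Step 4. The hot thionation may erode the cis relationship by ionization of the electron-rich benzylic C–O bond, or stall at partial conversion. The fallback introduces sulfur by O-alkylation and sulfhydrolysis instead of O/S exchange at phosphorus, and sets out from 7. Et3OBF4 in CH2Cl2 at 0 °C gives the lactonium salt (4S,5R)-2-ethoxy-4-methyl-5-(3,4,5-trimethoxyphenyl)-4,5-dihydro-3H-furan-1-ium tetrafluoroborate F5. NaSH in MeCN at −30 °C then displaces ethanol and returns to the route at 8.

Further compounds
F1 | step 6 | (5Z)-6-(dimethylamino)-1,1,1-trifluoro-5-methoxyhex-5-ene-2,4-dione | CN(C)/C=C(\OC)C(=O)CC(=O)C(F)(F)F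
F2 | step 6 | (3Z)-1-diazo-4-(dimethylamino)-3-methoxybut-3-en-2-one | CN(C)/C=C(\OC)C(=O)C=[N+]=[N-]
F3 | step 7 | (2R,3S)-3-methyl-2-(3,4,5-trimethoxyphenyl)-2,3-dihydro-1-benzofuran-5,6-dione | O=C1C(=O)C=C2O[C@@H](c3cc(OC)c(OC)c(OC)c3)[C@@H](C)C2=C1
F4 | step 7 | (2R,3S)-5-hydroxy-3-methyl-5-(prop-2-en-1-yl)-2-(3,4,5-trimethoxyphenyl)-2,3-dihydro-1-benzofuran-6(5H)-one (both C5 epimers) | O=C1C=C2O[C@@H](c3cc(OC)c(OC)c(OC)c3)[C@@H](C)C2=CC1(O)CC=C
F5 | step 4 | (4S,5R)-2-ethoxy-4-methyl-5-(3,4,5-trimethoxyphenyl)-4,5-dihydro-3H-furan-1-ium tetrafluoroborate | CCOC1=[O+][C@@H](c2cc(OC)c(OC)c(OC)c2)[C@@H](C)C1.F[B-](F)(F)F
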